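**Plan**

1. Retrosynthesis: (a) the pair C5–OH / side-chain C=O is read as a 4,5-dihydroisoxazole (N–O bond); (b) the ring bond C3–C4 (enone β-carbon to the CH2 next to the carbinol carbon) is cut to a primary iodide and an ethynyl ketone; (c) C5–O and C4–I are removed together by retro-iodoetherification to a β,γ-unsaturated ketoxime; (d) the three CH2 arms on C5 go back to a trimethylenemethane bis-silane, oleoyl chloride and 3-(trimethylsilyl)propynal.
2. Forward order: the chain is joined first (steps 1–4), the isoxazoline ring forms second (step 5), the cyclohexenone ring closes third at C3–C4 (step 7), and the isoxazoline is opened last to free the hydroxy ketone (step 8).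
3. Enabling feature: C4 is the carbon next to the oxygen-bearing quaternary C5, so it leaves a 5-exo iodoetherification as CH2I. It is also the γ-carbon of the C1(=O)–C2=C3 enone, so a C4 radical meets C3 as the β-carbon of an ynone whose carbonyl lies inside the forming six-membered ring.
4. Stereochemistry: the only stereocentre, C5 (R), is set by catalyst-controlled enantioselective iodoetherification in step 5 and is not touched afterwards. The (Z)-alkene comes intact from oleoyl chloride, and the carbinol made in step 3 is transient.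

Key step: step 7

Assumption: which pseudo-enantiomeric series of the cinchona catalyst gives the (R)-configured C–O centre on this dialkyl ketoxime is not known in advance; the series that does so is taken to be identified on the first batch of 10 and used.

**Step 1**
Reactants: 1 3-chloro-2-(chloromethyl)prop-1-ene
Product: 3 2-methylidenepropane-1,3-diylbis(trimethylsilane), via 2-(chloromethyl)allyltrimethylsilane 2 (not isolated)
Conditions: Mg turnings (2.4 equiv), Me3SiCl (2.4 equiv), THF, 0 °C to reflux
Reagents that add atoms: chlorotrimethylsilane, C[Si](C)(C)Cl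
Why: Barbier-type in situ Grignard formation at each allylic chloride with immediate C-silylation (which suppresses Wurtz coupling) is the standard entry to this bis(allylsilane); no stereocentre is formed.

**Step 2**
Reactants: 3 2-methylidenepropane-1,3-diylbis(trimethylsilane) (1.5 equiv); 4 (9Z)-octadec-9-enoyl chloride (oleoyl chloride)
Product: 5 (12Z)-2-[(trimethylsilyl)methyl]henicosa-1,12-dien-4-one
Conditions: TiCl4 (1.05 equiv), CH2Cl2, −78 °C
Reagents that add atoms: none
Why: Lewis-acid-mediated SE2' acylation of an allylsilane (Hosomi–Sakurai-type acylation) joins the oleoyl carbon to one terminus with allylic transposition, and the second allylsilane survives because the new keto group deactivates it and 3 is in excess; no stereocentre is formed and the (Z)-alkene is inert at −78 °C.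

**Step 3**
Reactants: 5 (12Z)-2-[(trimethylsilyl)methyl]henicosa-1,12-dien-4-one; 6 3-(trimethylsilyl)prop-2-ynal
Product: 7 (15Z)-3-hydroxy-5-methylidene-1-(trimethylsilyl)tetracos-15-en-1-yn-7-one (racemic at the carbinol)
Conditions: TiCl4 (1.1 equiv), CH2Cl2, −78 °C; aqueous NaHCO3 work-up
Reagents that add atoms: none
Why: Hosomi–Sakurai allylation of the TiCl4-activated ynal by the remaining allylsilane gives the homoallylic propargylic alcohol by 1,2-addition and regenerates the 1,1-disubstituted alkene; the new carbinol centre is formed without control, which is harmless because step 6 oxidises it away.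

**Step 4**
Reactants: 7 (15Z)-3-hydroxy-5-methylidene-1-(trimethylsilyl)tetracos-15-en-1-yn-7-one
Product: 9 (15Z)-7-(hydroxyimino)-5-methylidenetetracos-15-en-1-yn-3-ol (mixture of C=N isomers), via silylated oxime 8 (not isolated)
Conditions: NH2OH (50% aqueous, 1.5 equiv), MeOH, 23 °C; then K2CO3 (0.3 equiv), 23 °C
Reagents that add atoms: hydroxylamine, NO
Why: Hydroxylamine condenses with the only ketone to the ketoxime, which also protects the β,γ-unsaturated ketone from base-induced conjugation, and catalytic K2CO3 in methanol then cleaves the alkynyl C–Si bond; no new stereocentre is formed.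

**Step 5**
Reactants: 9 (15Z)-7-(hydroxyimino)-5-methylidenetetracos-15-en-1-yn-3-ol
Product: 10 1-[(5R)-3-[(8Z)-heptadec-8-en-1-yl]-5-(iodomethyl)-4,5-dihydro-1,2-oxazol-5-yl]but-3-yn-2-ol (both carbinol epimers)
Conditions: N-iodosuccinimide (1.2 equiv), 9-amino(9-deoxy)epi-dihydroquinidine 3,5-bis(trifluoromethyl)phenyl thiourea (10 mol %) or its dihydroquinine-derived pseudo-enantiomer, PhMe/CHCl3, −78 °C, dark
Reagents that add atoms: N-iodosuccinimide, O=C1CCC(=O)N1I
Why: In this catalytic enantioselective iodoetherification of a β,γ-unsaturated ketoxime the bifunctional amine–thiourea holds oxime and iodinating agent, iodine goes to the terminal CH2 and the oxime oxygen closes 5-exo on the disubstituted alkene carbon anti to iodine, so the quaternary C–O centre (R) is set by catalyst-controlled choice of the alkene face; only the oxime isomer with OH syn to the allylic CH2 can close, and the other is re-equilibrated and recycled.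

**Step 6**
Reactants: 10 1-[(5R)-3-[(8Z)-heptadec-8-en-1-yl]-5-(iodomethyl)-4,5-dihydro-1,2-oxazol-5-yl]but-3-yn-2-ol
Product: 11 1-[(5R)-3-[(8Z)-heptadec-8-en-1-yl]-5-(iodomethyl)-4,5-dihydro-1,2-oxazol-5-yl]but-3-yn-2-one
Conditions: Dess–Martin periodinane (1.3 equiv), CH2Cl2, 0 to 23 °C
Reagents that add atoms: none
Why: Dess–Martin oxidation converts the secondary propargylic alcohol into the ethynyl ketone under neutral conditions that leave the primary iodide, the isoxazoline and the (Z)-alkene untouched, and it removes the uncontrolled carbinol centre.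

**Step 7**
Reactants: 11 1-[(5R)-3-[(8Z)-heptadec-8-en-1-yl]-5-(iodomethyl)-4,5-dihydro-1,2-oxazol-5-yl]but-3-yn-2-one
Product: 12 (5R)-3-[(8Z)-heptadec-8-en-1-yl]-1-oxa-2-azaspiro[4.5]deca-2,8-dien-7-one
Conditions: (Me3Si)3SiH (1.3 equiv, syringe pump), AIBN (0.2 equiv), PhMe (0.005 M), 80 °C; stopped at full conversion of 11
Reagents that add atoms: none
Why: The tris(trimethylsilyl)silyl radical abstracts iodine from the CH2I carbon, the primary radical on the CH2 attached to the spiro C–O carbon adds to the unsubstituted terminal carbon of the ethynyl ketone, and the α-keto vinyl radical takes hydrogen from the silane to carry the chain. The closest known reaction type is the endo-mode radical (Giese-type) cyclisation of alkyl iodides onto ynones and onto enones whose carbonyl lies inside the forming ring. The cyclohexenone ring closes in the 6-endo-dig mode, which leaves the C2=C3 double bond necessarily cis inside the ring and conjugated to the ketone. No new stereocentre arises, and the spiro C–O centre from step 5 is not a radical site and is carried through unchanged. The step needs 6-endo closure over 5-exo-dig closure and over direct reduction: the first is secured by polarity (the nucleophilic alkyl radical attacks the ynone β-carbon, not the carbonyl-bearing α-carbon) and by the gem-disubstituted spiro carbon in the tether, the second by slow silane addition at high dilution.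

**Step 8**
Reactants: 12 (5R)-3-[(8Z)-heptadec-8-en-1-yl]-1-oxa-2-azaspiro[4.5]deca-2,8-dien-7-one
Product: 14 (5R)-5-hydroxy-5-[(10Z)-2-oxononadec-10-en-1-yl]cyclohex-2-en-1-one, via hydroxy imine 13 (not isolated)
Conditions: Mo(CO)6 (1.0 equiv), MeCN/H2O (15:1), 80 °C; neutral work-up
Reagents that add atoms: water, O
Why: Zerovalent molybdenum hexacarbonyl cleaves the isoxazoline N–O bond reductively and the resulting β-hydroxy imine hydrolyses in the aqueous medium (the classical unmasking of an isoxazoline as an aldol), which spares the C=C bonds and does not touch the carbinol C–O bond, so the (R) centre is retained.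

**Compound list**

1 | 3-chloro-2-(chloromethyl)prop-1-ene | C=C(CCl)CCl | starting material
2 | 2-(chloromethyl)allyltrimethylsilane | C=C(CCl)C[Si](C)(C)C | intermediate (not isolated)
3 | 2-methylidenepropane-1,3-diylbis(trimethylsilane) | C=C(C[Si](C)(C)C)C[Si](C)(C)C | intermediate
4 | (9Z)-octadec-9-enoyl chloride (oleoyl chloride) | CCCCCCCC/C=C\CCCCCCCC(=O)Cl | starting material
5 | (12Z)-2-[(trimethylsilyl)methyl]henicosa-1,12-dien-4-one | CCCCCCCC/C=C\CCCCCCCC(=O)CC(=C)C[Si](C)(C)C | intermediate
6 | 3-(trimethylsilyl)prop-2-ynal | C[Si](C)(C)C#CC=O | starting material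
7 | (15Z)-3-hydroxy-5-methylidene-1-(trimethylsilyl)tetracos-15-en-1-yn-7-one (racemic carbinol) | CCCCCCCC/C=C\CCCCCCCC(=O)CC(=C)CC(O)C#C[Si](C)(C)C | intermediate
8 | (15Z)-7-(hydroxyimino)-5-methylidene-1-(trimethylsilyl)tetracos-15-en-1-yn-3-ol | CCCCCCCC/C=C\CCCCCCCC(=NO)CC(=C)CC(O)C#C[Si](C)(C)C | intermediate (not isolated)
9 | (15Z)-7-(hydroxyimino)-5-methylidenetetracos-15-en-1-yn-3-ol (C=N isomers, racemic carbinol) | CCCCCCCC/C=C\CCCCCCCC(=NO)CC(=C)CC(O)C#C | intermediate
10 | 1-[(5R)-3-[(8Z)-heptadec-8-en-1-yl]-5-(iodomethyl)-4,5-dihydro-1,2-oxazol-5-yl]but-3-yn-2-ol (carbinol epimers) | CCCCCCCC/C=C\CCCCCCCC1=NO[C@](CI)(C1)CC(O)C#C | intermediate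
11 | 1-[(5R)-3-[(8Z)-heptadec-8-en-1-yl]-5-(iodomethyl)-4,5-dihydro-1,2-oxazol-5-yl]but-3-yn-2-one | CCCCCCCC/C=C\CCCCCCCC1=NO[C@](CI)(C1)CC(=O)C#C | intermediate
12 | (5R)-3-[(8Z)-heptadec-8-en-1-yl]-1-oxa-2-azaspiro[4.5]deca-2,8-dien-7-one | CCCCCCCC/C=C\CCCCCCCC1=NO[C@@]2(C1)CC=CC(=O)C2 | intermediate
13 | (5R)-5-hydroxy-5-[(10Z)-2-iminononadec-10-en-1-yl]cyclohex-2-en-1-one | CCCCCCCC/C=C\CCCCCCCC(=N)C[C@]1(O)CC=CC(=O)C1 | intermediate (not isolated)
14 | (5R)-5-hydroxy-5-[(10Z)-2-oxononadec-10-en-1-yl]cyclohex-2-en-1-one | CCCCCCCC/C=C\CCCCCCCC(=O)C[C@]1(O)CC=CC(=O)C1 | target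

**Step count and risks**

Total steps: 8. Longest linear sequence: 8 (from 1 to 14).

Steps most likely to fail:

1. Step 7 (radical ring closure). What may go wrong:
   - hydrogen transfer to the primary radical before it cyclises;
   - 5-exo-dig closure at the α-carbon of the ynone;
   - fragmentation of the C–O bond β to the radical (isoxazoline opening and re-closure, which would also erode the configuration);
   - Z-to-E isomerisation of the remote alkene by reversible silyl-radical addition if the chain keeps running after the iodide is consumed.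

   Fallback, setting out from 11 and returning at 12: conjugate hydroiodination of the ynone (NaI, AcOH, 23 °C) should give (3Z)-1-[(5R)-3-[(8Z)-heptadec-8-en-1-yl]-5-(iodomethyl)-4,5-dihydro-1,2-oxazol-5-yl]-4-iodobut-3-en-2-one F1. A nickel-catalysed intramolecular reductive cross-electrophile coupling of its vinyl iodide with its primary alkyl iodide (NiI2, 4,4'-di-tert-butyl-2,2'-bipyridine, Mn powder, DMA, high dilution) then closes the same ring bond on the metal instead of in a free-radical chain and should give 12.

2. Step 5 (enantioselective iodoetherification). What may go wrong: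
   - poor facial selectivity on a dialkyl ketoxime;
   - incomplete conversion because only one C=N isomer can close through oxygen;
   - disturbance of the hydrogen-bonding catalyst by the free carbinol.

   Fallback, setting out from 7 and returning at 11: the approach changes from catalyst control to resolution through the temporary carbinol.
   - Kinetic resolution of 7 with Candida antarctica lipase B and vinyl acetate should leave one alcohol enantiomer, drawn as (3S,15Z)-3-hydroxy-5-methylidene-1-(trimethylsilyl)tetracos-15-en-1-yn-7-one F2, beside (3R,15Z)-5-methylidene-7-oxo-1-(trimethylsilyl)tetracos-15-en-1-yn-3-yl acetate F3. Either series serves, since this centre is oxidised later.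
   - The conditions of step 4 should convert F2 into (3S,15Z)-7-(hydroxyimino)-5-methylidenetetracos-15-en-1-yn-3-ol F4.
   - Uncatalysed iodoetherification (I2, NaHCO3, MeCN, 0 °C) should then give two diastereomers, (2S)-1-[(5R)-3-[(8Z)-heptadec-8-en-1-yl]-5-(iodomethyl)-4,5-dihydro-1,2-oxazol-5-yl]but-3-yn-2-ol F5 and (2S)-1-[(5S)-3-[(8Z)-heptadec-8-en-1-yl]-5-(iodomethyl)-4,5-dihydro-1,2-oxazol-5-yl]but-3-yn-2-ol F6, to be separated on silica gel.
   - Dess–Martin oxidation of F5 as in step 6 should give 11.

3. Step 8 (unmasking in the presence of the enone). What may go wrong: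
   - dehydration of the β-hydroxy ketone towards the phenol under the hot conditions;
   - retro-aldol cleavage;
   - aza-Michael capture of the ring enone by the transient N–H imine.

   Fallback, setting out from 12 and returning at 14: the enone is taken out of play during the unmasking.
   - Luche reduction (NaBH4, CeCl3·7H2O, MeOH, −78 °C) should give (5R)-3-[(8Z)-heptadec-8-en-1-yl]-1-oxa-2-azaspiro[4.5]deca-2,8-dien-7-ol F7 as a mixture of carbinol epimers.
   - N–O cleavage with Mo(CO)6 in MeCN/H2O, now without an enone, should give (10Z)-1-[(1S)-1,5-dihydroxycyclohex-3-en-1-yl]nonadec-10-en-2-one F8.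
   - MnO2 in CH2Cl2 should oxidise only the secondary allylic alcohol and give 14.

**Further compounds**

F1 | step 7 | (3Z)-1-[(5R)-3-[(8Z)-heptadec-8-en-1-yl]-5-(iodomethyl)-4,5-dihydro-1,2-oxazol-5-yl]-4-iodobut-3-en-2-one | CCCCCCCC/C=C\CCCCCCCC1=NO[C@](CI)(C1)CC(=O)/C=C\I
F2 | step 5 | (3S,15Z)-3-hydroxy-5-methylidene-1-(trimethylsilyl)tetracos-15-en-1-yn-7-one | CCCCCCCC/C=C\CCCCCCCC(=O)CC(=C)C[C@H](O)C#C[Si](C)(C)C
F3 | step 5 | (3R,15Z)-5-methylidene-7-oxo-1-(trimethylsilyl)tetracos-15-en-1-yn-3-yl acetate | CCCCCCCC/C=C\CCCCCCCC(=O)CC(=C)C[C@@H](OC(C)=O)C#C[Si](C)(C)C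
F4 | step 5 | (3S,15Z)-7-(hydroxyimino)-5-methylidenetetracos-15-en-1-yn-3-ol | CCCCCCCC/C=C\CCCCCCCC(=NO)CC(=C)C[C@H](O)C#C
F5 | step 5 | (2S)-1-[(5R)-3-[(8Z)-heptadec-8-en-1-yl]-5-(iodomethyl)-4,5-dihydro-1,2-oxazol-5-yl]but-3-yn-2-ol | CCCCCCCC/C=C\CCCCCCCC1=NO[C@](CI)(C1)C[C@H](O)C#C
F6 | step 5 | (2S)-1-[(5S)-3-[(8Z)-heptadec-8-en-1-yl]-5-(iodomethyl)-4,5-dihydro-1,2-oxazol-5-yl]but-3-yn-2-ol | CCCCCCCC/C=C\CCCCCCCC1=NO[C@@](CI)(C1)C[C@H](O)C#C
F7 | step 8 | (5R)-3-[(8Z)-heptadec-8-en-1-yl]-1-oxa-2-azaspiro[4.5]deca-2,8-dien-7-ol | CCCCCCCC/C=C\CCCCCCCC1=NO[C@@]2(C1)CC=CC(O)C2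
F8 | step 8 | (10Z)-1-[(1S)-1,5-dihydroxycyclohex-3-en-1-yl]nonadec-10-en-2-one | CCCCCCCC/C=C\CCCCCCCC(=O)C[C@]1(O)CC=CC(O)C1
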